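## Retrosynthetic overview

1. Target ⇒ cut the bond between pyranone C6 and the first chain CH2. The fragments are a C6‑zincated 2‑methoxy‑4‑pyranone and (S)‑11‑iodoundecan‑2‑yl acetate, joined by sp2–sp3 Negishi coupling. The zincated pyranone is a metalated enol ether (masked acyl anion) and a β‑acylvinyl d3 donor, at a carbon that is normally a Michael acceptor.
2. Iodo acetate ⇐ Finkelstein ⇐ chloro acetate ⇐ Cu‑catalysed opening of (S)‑propylene oxide (source of the only stereocentre) by 8‑chlorooctylmagnesium bromide, with acetylation in the same pot.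
3. C6–H pyranone ⇐ O‑methylation of 3‑ethyl‑4‑hydroxy‑5‑methyl‑2‑pyranone ⇐ lactonisation of a formyl keto ester ⇐ dianion of methyl 2‑ethyl‑3‑oxopentanoate + methyl formate ⇐ methyl 3‑oxopentanoate + EtI.
4. Ring order: the single ring (the pyranone) is closed in step 2, before the side chain is attached in the last step.

Assumption: the target stereocentre reads as S; simple atom‑delivering reagents (EtI, HCO2Me, MeOTf, Ac2O, NaI) are listed under "Reagents that add atoms" and are not numbered.

## Route

Step 1
Reactants: 1 methyl 3‑oxopentanoate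
Product: 2 methyl 2‑ethyl‑3‑oxopentanoate (racemic)
Conditions: EtI (1.1 equiv), K2CO3, acetone, reflux
Reagents that add atoms: iodoethane, CCI
Why: Acetoacetic‑ester‑type C‑alkylation of the doubly activated methylene of a β‑keto ester with a primary iodide under mild carbonate conditions, which favours mono‑alkylation.

Step 2
Reactants: 2 methyl 2‑ethyl‑3‑oxopentanoate
Product: 4 3‑ethyl‑4‑hydroxy‑5‑methyl‑2H‑pyran‑2‑one, via formyl keto ester 3 (not isolated)
Conditions: LDA (2.1 equiv), THF, −78 → 0 °C; HCO2Me (0.5 equiv), −78 °C → rt; 1 M HCl; crude, DBU, PhMe, 60 °C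
Reagents that add atoms: methyl formate, COC=O
Why: Weiler dianion chemistry, in which the γ‑carbanion of the dianion of 2 undergoes crossed Claisen formylation (the acidic product consumes a second equivalent of dianion, hence the excess of cheap 2, recovered by base extraction of acidic 4), followed by DBU‑mediated lactonisation of the hydroxymethylene enol onto the ester; the stereocentres of 2 and 3 vanish in the unsaturated ring.

Step 3
Reactants: 4 3‑ethyl‑4‑hydroxy‑5‑methyl‑2H‑pyran‑2‑one
Product: 5 3‑ethyl‑2‑methoxy‑5‑methyl‑4H‑pyran‑4‑one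
Conditions: MeOTf (1.2 equiv), CH2Cl2, 0 °C → rt; aq. NaHCO3
Reagents that add atoms: methyl trifluoromethanesulfonate, COS(=O)(=O)C(F)(F)F
Why: Regioselective O‑methylation of a neutral 4‑hydroxy‑2‑pyranone by a hard methylating agent at the most basic oxygen, the lactone carbonyl (the 4‑OH is flanked by Et and Me and is not deprotonated), so that proton loss from the 2‑methoxy‑4‑hydroxypyrylium ion gives the α‑methoxy‑γ‑pyranone.

Step 4
Reactants: 6 1‑bromo‑8‑chlorooctane; 7 (S)‑2‑methyloxirane
Product: 10 (S)‑11‑chloroundecan‑2‑yl acetate, via 8‑chlorooctylmagnesium bromide 8 (not isolated), via bromomagnesium (S)‑11‑chloroundecan‑2‑olate 9 (not isolated)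
Conditions: Mg, THF, 40 °C; CuI (10 mol%), 7 (1.2 equiv), −30 → 0 °C; Ac2O, DMAP (cat.), 0 °C → rt
Reagents that add atoms: acetic anhydride, CC(=O)OC(C)=O
Why: Selective Mg insertion into C–Br over C–Cl, Cu(I)‑catalysed SN2 opening of the epoxide at its unsubstituted carbon (the stereocentre of 7 is not touched and becomes the S carbinol carbon), and acetylation of the magnesium alkoxide in the same pot.

Step 5
Reactants: 10 (S)‑11‑chloroundecan‑2‑yl acetate
Product: 11 (S)‑11‑iodoundecan‑2‑yl acetate
Conditions: NaI (3 equiv), 2‑butanone, reflux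
Reagents that add atoms: sodium iodide, [Na+].[I-]
Why: Finkelstein SN2 halide exchange at the primary chloride, driven by precipitation of NaCl; the secondary acetate and its stereocentre are inert.

Step 6
Reactants: 5 3‑ethyl‑2‑methoxy‑5‑methyl‑4H‑pyran‑4‑one; 11 (S)‑11‑iodoundecan‑2‑yl acetate
Product: 13 (S)‑11‑(5‑ethyl‑6‑methoxy‑3‑methyl‑4‑oxo‑4H‑pyran‑2‑yl)undecan‑2‑yl acetate, via pyranylzinc chloride 12 (not isolated)
Conditions: TMPZnCl·LiCl (1.3 equiv), THF, 25 °C; then 11, Pd2(dba)3 (2 mol%), PCyp3 (8 mol%), N‑methylimidazole, THF/NMP, 80 °C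
Reagents that add atoms: none
Why: Proposed new method: C6–H is the only sp2 C–H of 5 (α to the ring oxygen, β to the carbonyl), so the hindered, non‑nucleophilic zinc amide should metalate it to an α‑alkoxyvinyl/β‑acylvinyl zinc species, which makes the normally electrophilic C6 a donor (closest known: C2‑zincation of chromones and 4‑quinolones with TMP–zinc bases), and this donor is joined to the electrophilic CH2–I of 11 by Pd/trialkylphosphine Negishi coupling of unactivated primary alkyl iodides with aryl‑ and alkenylzinc halides (closest known), conditions that tolerate the acetate and leave the remote stereocentre untouched.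

## Compound list

1 | methyl 3‑oxopentanoate | CCC(=O)CC(=O)OC | starting material
2 | methyl 2‑ethyl‑3‑oxopentanoate (racemic) | CCC(=O)C(CC)C(=O)OC | intermediate
3 | methyl 2‑ethyl‑4‑methyl‑3,5‑dioxopentanoate (formyl keto ester; stereoisomer/enol mixture) | CCC(C(=O)OC)C(=O)C(C)C=O | intermediate (not isolated)
4 | 3‑ethyl‑4‑hydroxy‑5‑methyl‑2H‑pyran‑2‑one | CCC1=C(O)C(C)=COC1=O | intermediate
5 | 3‑ethyl‑2‑methoxy‑5‑methyl‑4H‑pyran‑4‑one | CCc1c(OC)occ(C)c1=O | intermediate
6 | 1‑bromo‑8‑chlorooctane | ClCCCCCCCCBr | starting material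
7 | (S)‑2‑methyloxirane ((S)‑propylene oxide) | C[C@H]1CO1 | starting material
8 | 8‑chlorooctylmagnesium bromide | ClCCCCCCCC[Mg]Br | intermediate (not isolated)
9 | bromomagnesium (S)‑11‑chloroundecan‑2‑olate | ClCCCCCCCCC[C@H](C)O[Mg]Br | intermediate (not isolated)
10 | (S)‑11‑chloroundecan‑2‑yl acetate | ClCCCCCCCCC[C@H](C)OC(C)=O | intermediate
11 | (S)‑11‑iodoundecan‑2‑yl acetate | ICCCCCCCCC[C@H](C)OC(C)=O | intermediate
12 | (5‑ethyl‑6‑methoxy‑3‑methyl‑4‑oxo‑4H‑pyran‑2‑yl)zinc chloride (LiCl complex) | CCc1c(OC)oc([Zn]Cl)c(C)c1=O | intermediate (not isolated)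
13 | (S)‑11‑(5‑ethyl‑6‑methoxy‑3‑methyl‑4‑oxo‑4H‑pyran‑2‑yl)undecan‑2‑yl acetate | CCc1c(OC)oc(CCCCCCCCC[C@H](C)OC(C)=O)c(C)c1=O | target

## Summary

Total step count: 6.
Longest linear sequence: 4 steps (steps 1, 2, 3, 6); the side‑chain branch is 2 steps (4, 5) before the convergent step 6.

## Steps most likely to fail, with fallbacks

Step 6 (zincation of 5 and alkyl Negishi coupling). The zinc amide may be too weak to metalate the electron‑rich pyranone, or the pyranylzinc may transmetalate poorly. The fallback sets out from 5 and 11 and comes back at 13. Compound 5 is lithiated briefly with LiTMP in THF at −78 °C and quenched at once with I2 to give 3‑ethyl‑6‑iodo‑2‑methoxy‑5‑methyl‑4H‑pyran‑4‑one F1. F1 and the alkyl iodide 11 are then joined by nickel‑catalysed reductive cross‑electrophile coupling (NiI2, 4,4'‑di‑tert‑butyl‑2,2'‑bipyridine, Zn dust, NaI, DMA, 60 °C). Here the C6–Ni species from oxidative addition captures the alkyl radical derived from 11, so no preformed pyranyl‑metal reagent has to survive in solution and the acetate is tolerated.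

Step 3 (regioselective O‑methylation). The isomeric 4‑methoxy‑2‑pyranone may form in part. The fallback sets out from 3 (taken on after the acid quench of step 2, before DBU) and comes back at 5, bypassing 4. Compound 3 is treated with Tf2O and 2,6‑di‑tert‑butyl‑4‑methylpyridine in CH2Cl2 at −78 → 0 °C. O‑triflation of the hydroxymethylene enol gives methyl 2‑ethyl‑4‑methyl‑3‑oxo‑5‑(trifluoromethylsulfonyloxy)pent‑4‑enoate F2. The ester carbonyl oxygen then closes onto the activated CH by 6‑endo addition–elimination, and loss of the C3 proton gives 5 with the ester methoxy group retained, so no methylation step and no regiochemical choice remain. This cyclodehydration is reasoned from mechanism and is not an established procedure.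

Step 2 (dianion formylation and lactonisation). Formylation of the dianion may be low‑yielding or the formyl keto ester may deformylate. The fallback sets out from 2 and comes back at 4. Compound 2 is heated with tert‑butoxybis(dimethylamino)methane in toluene at 100 °C. Only the C4 methylene can form a stable enaminone, giving methyl (E)‑5‑(dimethylamino)‑2‑ethyl‑4‑methyl‑3‑oxopent‑4‑enoate F3. Warming F3 in aqueous HCl/AcOH hydrolyses the vinylogous amide and lactonises the resulting hydroxymethylene enol onto the ester to give 4, with no strong base or Claisen step.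

## Further compounds

F1 | step 6 | 3‑ethyl‑6‑iodo‑2‑methoxy‑5‑methyl‑4H‑pyran‑4‑one | CCc1c(OC)oc(I)c(C)c1=O
F2 | step 3 | methyl 2‑ethyl‑4‑methyl‑3‑oxo‑5‑(trifluoromethylsulfonyloxy)pent‑4‑enoate | CCC(C(=O)OC)C(=O)C(C)=COS(=O)(=O)C(F)(F)F
F3 | step 2 | methyl (E)‑5‑(dimethylamino)‑2‑ethyl‑4‑methyl‑3‑oxopent‑4‑enoate | CCC(C(=O)OC)C(=O)/C(C)=C/N(C)C
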